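The target is the monoacetate of an anti-1,3-diol whose C2 axis runs through C4, so O3 and O5 of the heptane chain are homotopic. The plan therefore builds the achiral syn (meso) diol, lets a lipase put the acetate on one carbinol, and then inverts the other: the C5 triflate is displaced from the rear by the carbonyl oxygen of the C3 acetate, closing a transient 2-methyl-1,3-dioxan-2-ylium ring (O3, acetyl carbon, O5, C5, C4, C3) that water opens to the anti monoacetate, no matter which ring oxygen ends up acetylated. The precursor is the bis-benzyl-protected (3R,5S) hydroxy acetate; hydrogenolysis then gives the target.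

Key step: step 6

Assumption: the lipase is taken to follow the usual empirical size rule for secondary alcohols and to acetylate the (R)-configured carbinol of the meso diol; this sense has to be confirmed on compound 11 (for example through its MTPA esters) before the key step.

Remark: the configurations were checked from the SMILES; 15 and 16 are (3R,5R) (anti), 9 and 11 are (3R,5S) (syn). In the syn monoacetate 11 a 1,3-acetyl shift from O3 to O5 gives the enantiomer, so 11 is kept away from base and used at once; in the anti compounds 15 and 16 the same shift is degenerate.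

Step 1
Reactants: 1 4-(4-hydroxyphenyl)butan-2-one; 2 benzyl bromide
Product: 3 4-[4-(benzyloxy)phenyl]butan-2-one
Conditions: BnBr (1.1 equiv), K2CO3, acetone, reflux
Reagents that add atoms: none
Why: Williamson ether synthesis, in which the phenoxide formed with K2CO3 is O-benzylated by SN2 while the far less acidic ketone is not enolised by the carbonate.

Step 2
Reactants: 4 3-(4-hydroxyphenyl)propanoic acid; 2 benzyl bromide (2 equiv)
Product: 5 benzyl 3-[4-(benzyloxy)phenyl]propanoate
Conditions: BnBr (2.3 equiv), K2CO3 (3 equiv), DMF, 60 °C
Reagents that add atoms: none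
Why: Williamson etherification of the phenoxide together with SN2 O-alkylation of the carboxylate protects the phenol and supplies the ester needed as acyl donor in one operation, so no separate esterification is required.

Step 3
Reactants: 3 4-[4-(benzyloxy)phenyl]butan-2-one (2 equiv); 5 benzyl 3-[4-(benzyloxy)phenyl]propanoate
Product: 8 1,7-bis[4-(benzyloxy)phenyl]heptane-3,5-dione, via lithium enolate 6 (not isolated), via lithium diketonate 7 (not isolated)
Conditions: LiN(i-Pr)2 (2.1 equiv), THF, −78 °C; then 5 (1.0 equiv), −78 → 0 °C; 1 M HCl
Reagents that add atoms: none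
Why: Crossed Claisen condensation, in which the amide base removes a methyl proton of 3 at low temperature to give the kinetic enolate 6 that is C-acylated by ester 5, the second equivalent of 6 turning the more acidic product into diketonate 7 (which blocks a second acylation and regenerates recoverable 3) before acid releases 8.

Step 4
Reactants: 8 1,7-bis[4-(benzyloxy)phenyl]heptane-3,5-dione
Product: 9 (3R,5S)-1,7-bis[4-(benzyloxy)phenyl]heptane-3,5-diol (meso, syn)
Conditions: TiCl4 (1.1 equiv), BH3·pyridine (2.2 equiv), CH2Cl2, −78 °C; 1 M HCl; recrystallisation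
Reagents that add atoms: none
Why: Chelation-controlled hydride reduction of a 1,3-diketone, in which titanium holds first the dicarbonyl and then the β-titanoxy ketone in a six-membered chelate so that external hydride reaches the second carbonyl on the face that gives the 1,3-syn diol, both enantiomers of the intermediate aldolate converging on the same achiral meso compound and residual anti diol being removed by crystallisation.

Step 5
Reactants: 9 (3R,5S)-1,7-bis[4-(benzyloxy)phenyl]heptane-3,5-diol; 10 vinyl acetate (3 equiv)
Product: 11 (3R,5S)-1,7-bis[4-(benzyloxy)phenyl]-5-hydroxyheptan-3-yl acetate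
Conditions: Burkholderia cepacia lipase (Amano PS, immobilised), t-BuOMe, 30 °C; filtration, chromatography on neutral silica
Reagents that add atoms: none
Why: Lipase-catalysed irreversible transesterification of a meso diol, in which the enzyme is acetylated by vinyl acetate (the enol set free tautomerises to acetaldehyde) and, by the empirical size rule, passes the acetyl group to the (R)-configured carbinol whose larger substituent is the chain bearing the other hydroxyl, so the enzyme should set the absolute configuration as 3R acetate and 5S alcohol, while any over-acylation should consume mainly the minor enantiomer.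

Step 6
Reactants: 11 (3R,5S)-1,7-bis[4-(benzyloxy)phenyl]-5-hydroxyheptan-3-yl acetate
Product: 15 (3R,5R)-1,7-bis[4-(benzyloxy)phenyl]-5-hydroxyheptan-3-yl acetate, via triflate 12 (not isolated), via dioxanylium triflate 13 (not isolated), via ortho acid 14 (not isolated)
Conditions: Tf2O (1.2 equiv), 2,6-di-tert-butyl-4-methylpyridine (3 equiv), CH2Cl2, −78 → −20 °C; then H2O, THF, 0 °C → rt
Reagents that add atoms: water, O
Why: Tf2O and the hindered pyridine base convert the only free hydroxyl of 11 (the phenols are benzylated) into the secondary triflate 12, whose C5–O bond is broken by rearside attack of the carbonyl oxygen of the C3 acetate in an intramolecular SN2 displacement that forms the new C5–O bond and the 2-methyl-1,3-dioxan-2-ylium ion 13; water then adds to the cationic carbon to give ortho acid 14, which collapses to hydroxy acetate 15. The closest known reaction type is the inversion of hydroxy esters by neighbouring acyloxy participation through cyclic acyloxonium ions that are opened by water, as in the wet Woodward–Prévost manifold. The transient six-membered ring (O3, acetyl carbon, carbonyl oxygen, C5, C4, C3) closes in the 6-exo-tet mode, the triflate leaving from outside the ring. C5 is inverted from S to R stereospecifically because the tethered nucleophile can reach it only anti to the leaving group, while C3 is untouched and relays the configuration set by the enzyme. The step needs substitution to win over β-elimination and needs no regiocontrol in the ring opening: the first is secured by the internal nucleophile held in a chair-like six-membered transition state, the low temperature and a base that cannot be alkylated, the second by the C2 axis through C4 of the anti diol, which makes O3 and O5 homotopic so that both modes of collapse of 14, and even direct attack of water on 12, should give the same compound 15.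

Step 7
Reactants: 15 (3R,5R)-1,7-bis[4-(benzyloxy)phenyl]-5-hydroxyheptan-3-yl acetate
Product: 16 (3R,5R)-5-hydroxy-1,7-bis(4-hydroxyphenyl)heptan-3-yl acetate
Conditions: H2 (1 atm), 10% Pd/C, EtOAc/EtOH, rt
Reagents that add atoms: none
Why: Heterogeneous catalytic hydrogenolysis of the two aryl benzyl ethers under neutral conditions should leave the secondary acetate, the secondary alcohol and both stereocentres untouched, and any acetyl shift between O3 and O5 is degenerate in the C2-symmetric anti diol.

Compound list
1 | 4-(4-hydroxyphenyl)butan-2-one | CC(=O)CCc1ccc(O)cc1 | starting material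
2 | benzyl bromide | BrCc1ccccc1 | starting material
3 | 4-[4-(benzyloxy)phenyl]butan-2-one | CC(=O)CCc1ccc(OCc2ccccc2)cc1 | intermediate
4 | 3-(4-hydroxyphenyl)propanoic acid | OC(=O)CCc1ccc(O)cc1 | starting material
5 | benzyl 3-[4-(benzyloxy)phenyl]propanoate | O=C(OCc1ccccc1)CCc1ccc(OCc2ccccc2)cc1 | intermediate
6 | lithium 4-[4-(benzyloxy)phenyl]but-1-en-2-olate (kinetic enolate of 3, not isolated) | [Li+].[O-]C(=C)CCc1ccc(OCc2ccccc2)cc1 | intermediate
7 | lithium (Z)-1,7-bis[4-(benzyloxy)phenyl]-5-oxohept-3-en-3-olate (not isolated) | [Li+].[O-]/C(CCc1ccc(OCc2ccccc2)cc1)=C\C(=O)CCc1ccc(OCc2ccccc2)cc1 | intermediate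
8 | 1,7-bis[4-(benzyloxy)phenyl]heptane-3,5-dione | O=C(CCc1ccc(OCc2ccccc2)cc1)CC(=O)CCc1ccc(OCc2ccccc2)cc1 | intermediate
9 | (3R,5S)-1,7-bis[4-(benzyloxy)phenyl]heptane-3,5-diol (meso, syn) | O[C@H](CCc1ccc(OCc2ccccc2)cc1)C[C@@H](O)CCc1ccc(OCc2ccccc2)cc1 | intermediate
10 | vinyl acetate | C=COC(C)=O | starting material
11 | (3R,5S)-1,7-bis[4-(benzyloxy)phenyl]-5-hydroxyheptan-3-yl acetate | CC(=O)O[C@H](CCc1ccc(OCc2ccccc2)cc1)C[C@@H](O)CCc1ccc(OCc2ccccc2)cc1 | intermediate
12 | (3R,5S)-1,7-bis[4-(benzyloxy)phenyl]-5-{[(trifluoromethyl)sulfonyl]oxy}heptan-3-yl acetate (not isolated) | CC(=O)O[C@H](CCc1ccc(OCc2ccccc2)cc1)C[C@@H](OS(=O)(=O)C(F)(F)F)CCc1ccc(OCc2ccccc2)cc1 | intermediate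
13 | (4R,6R)-4,6-bis{2-[4-(benzyloxy)phenyl]ethyl}-2-methyl-1,3-dioxan-2-ylium trifluoromethanesulfonate (4,6-trans, not isolated) | CC1=[O+][C@H](CCc2ccc(OCc3ccccc3)cc2)C[C@@H](CCc2ccc(OCc3ccccc3)cc2)O1.[O-]S(=O)(=O)C(F)(F)F | intermediate
14 | (4R,6R)-4,6-bis{2-[4-(benzyloxy)phenyl]ethyl}-2-methyl-1,3-dioxan-2-ol (ortho acid, not isolated) | CC1(O)O[C@H](CCc2ccc(OCc3ccccc3)cc2)C[C@@H](CCc2ccc(OCc3ccccc3)cc2)O1 | intermediate
15 | (3R,5R)-1,7-bis[4-(benzyloxy)phenyl]-5-hydroxyheptan-3-yl acetate | CC(=O)O[C@H](CCc1ccc(OCc2ccccc2)cc1)C[C@H](O)CCc1ccc(OCc2ccccc2)cc1 | intermediate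
16 | (3R,5R)-5-hydroxy-1,7-bis(4-hydroxyphenyl)heptan-3-yl acetate | CC(=O)O[C@H](CCc1ccc(O)cc1)C[C@H](O)CCc1ccc(O)cc1 | target

Total step count: 7. Longest linear sequence: 6 steps (step 1 or step 2, then steps 3 to 7).

Steps most likely to fail

Step 6. The secondary triflate may lose triflic acid by β-elimination towards C4 or C6, or decompose on warming, before the acetate carbonyl has closed the ring. An acetyl shift in 11 before activation would also lower the optical purity. The fallback sets out from diketone 8 and comes back at 15, and it needs no inversion. Asymmetric hydrogenation of both carbonyl groups with RuCl2[(R)-BINAP] (H2, MeOH/CH2Cl2) should give the anti diol under catalyst control at both centres, here (3R,5R)-1,7-bis[4-(benzyloxy)phenyl]heptane-3,5-diol F1. The ligand sense is chosen by analogy with pentane-2,4-dione and is to be confirmed. MeC(OMe)3 with catalytic pyridinium p-toluenesulfonate in CH2Cl2 would then give the cyclic orthoester (4R,6R)-4,6-bis{2-[4-(benzyloxy)phenyl]ethyl}-2-methoxy-2-methyl-1,3-dioxane F2. Dilute aqueous acetic acid should open it to 15, again without a regiochemical question because the diol is C2-symmetric.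

Step 5. Acyl transfer may be slow and may discriminate poorly between the two enantiotopic hydroxyls, because both substituents at each carbinol are long chains, or it may take place at the (S)-carbinol. The fallback sets out from diol 9 and comes back at 11. Exhaustive acetylation (Ac2O, DMAP, pyridine) gives the meso diester (3R,5S)-1,7-bis[4-(benzyloxy)phenyl]heptane-3,5-diyl diacetate F3, which is then hydrolysed enzymatically in pH 7 phosphate buffer with a cosolvent. In the hydrolytic mode an enzyme removes the acetate that it would have put on. A hydrolase that prefers the (S)-carbinol, useless for acylation, should therefore cleave the (5S)-acetate of F3 and leave 11. This mode also admits esterases such as pig liver esterase, which cannot be used with vinyl acetate in an organic solvent.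

Step 4. Hydride delivery to the second carbonyl may be insufficiently face-selective, leaving anti diol that is hard to remove, or the Lewis acid may attack the benzyl ethers. The fallback sets out from ester 5 and ketone 3 and comes back at 9. i-Bu2AlH in CH2Cl2 at −78 °C should reduce 5 to the aldehyde 3-[4-(benzyloxy)phenyl]propanal F4. Aldol addition of lithium enolate 6 (from 3, LiN(i-Pr)2, THF, −78 °C) to it would give racemic 1,7-bis[4-(benzyloxy)phenyl]-5-hydroxyheptan-3-one F5. Narasaka–Prasad reduction (Et2BOMe, NaBH4, THF/MeOH, −78 °C) of the boron chelate should then give the syn diol. Because the syn diol is meso, both enantiomers of the aldol end in 9.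

Further compounds
F1 | step 6 | (3R,5R)-1,7-bis[4-(benzyloxy)phenyl]heptane-3,5-diol | O[C@H](CCc1ccc(OCc2ccccc2)cc1)C[C@H](O)CCc1ccc(OCc2ccccc2)cc1
F2 | step 6 | (4R,6R)-4,6-bis{2-[4-(benzyloxy)phenyl]ethyl}-2-methoxy-2-methyl-1,3-dioxane | COC1(C)O[C@H](CCc2ccc(OCc3ccccc3)cc2)C[C@@H](CCc2ccc(OCc3ccccc3)cc2)O1
F3 | step 5 | (3R,5S)-1,7-bis[4-(benzyloxy)phenyl]heptane-3,5-diyl diacetate | CC(=O)O[C@H](CCc1ccc(OCc2ccccc2)cc1)C[C@@H](OC(C)=O)CCc1ccc(OCc2ccccc2)cc1
F4 | step 4 | 3-[4-(benzyloxy)phenyl]propanal | O=CCCc1ccc(OCc2ccccc2)cc1
F5 | step 4 | rac-1,7-bis[4-(benzyloxy)phenyl]-5-hydroxyheptan-3-one | O=C(CCc1ccc(OCc2ccccc2)cc1)CC(O)CCc1ccc(OCc2ccccc2)cc1
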